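The 2,2-dimethylchromane is not closed from a prenylated phenol. Its aryl carbon C8a sits between C4a (which carries C4 of the dihydropyran ring) and the biaryl carbon C8 of the benzo ring, and it is treated as the ipso carbon of an aryl iodide. A palladium/norbornene domino joins 3-chloro-4-iodobenzaldehyde and 4-bromo-2-methylbutan-2-ol: the C4a–H position is alkylated first, then the dihydropyran ring closes by forming the O1–C8a aryl ether bond. One operation thus gives the chromane with the formyl group (for the first flavone) and the chlorine (for the biaryl bond) in place. Flavone construction, a borylation/Suzuki union with 8-iodoapigenin tribenzyl ether and hydrogenolysis finish the synthesis.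

Key step: step 1

Assumption: the target has no stereocenter and its biaryl axis is drawn without configuration, so no axial control is planned; 1 and 2 are taken as catalogue compounds, and all phenols travel as benzyl ethers because the tertiary alkyl aryl ether of the chromane would not survive the Lewis acids that cleave methyl ethers.

Step 1
Reactants: 1 3-chloro-4-iodobenzaldehyde; 2 4-bromo-2-methylbutan-2-ol
Product: 3 8-chloro-2,2-dimethylchromane-6-carbaldehyde
Conditions: Pd(OAc)2 (10 mol%), tri(2-furyl)phosphine (22 mol%), norbornene (2 equiv), Cs2CO3 (3 equiv), MeCN, 90 °C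
Reagents that add atoms: none
Why: Proposed new method: a Catellani-type palladium/norbornene domino terminated by the alcohol that the alkyl bromide itself carries; zerovalent palladium inserts into the C–I bond of 1, norbornene insertion and ortho C–H palladation give the aryl-norbornyl palladacycle, and this divalent palladacycle adds the primary C–Br bond of 2 to give a tetravalent palladium species that reductively eliminates the aryl–CH2 bond at the only free ortho carbon (later C4a). With both ortho positions filled, norbornene is expelled by β-carbon elimination and Cs2CO3 turns the aryl-palladium bromide into a seven-membered aryl-palladium alkoxide chelate. C(aryl)–O reductive elimination from this chelate at the ipso carbon (later C8a) closes the six-membered dihydropyran ring, the same mode of closure as in the Buchwald–Hartwig-type intramolecular etherification of tertiary alcohols, and no stereocenter is formed. The closest known reaction types are the palladium/norbornene ortho-alkylation with ipso amination by bromoalkylamines and the palladium/norbornene annulation of aryl iodides with epoxides to 2,3-dihydrobenzofurans; the six-membered C–O termination with a bromo alcohol is the unproven part. The step needs a single ortho-alkylation, C–O termination in preference to protodepalladation, and an intact C–Cl bond and formyl group: the chlorine blocks the second ortho carbon and enforces norbornene extrusion (ortho effect), the tertiary alkoxide has no β-hydrogen on its carbinol carbon, the para-formyl group accelerates C–O reductive elimination, and a triarylphosphine-type palladium catalyst with carbonate base should neither insert into the aryl chloride nor attack the aldehyde at 90 °C.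

Step 2
Reactants: 4 1-(2,4,6-trihydroxyphenyl)ethan-1-one (phloroacetophenone)
Product: 5 1-[2,4-bis(benzyloxy)-6-hydroxyphenyl]ethan-1-one
Conditions: BnBr (2.1 equiv), K2CO3, DMF, rt
Reagents that add atoms: benzyl bromide, BrCc1ccccc1
Why: Williamson etherification in which the para hydroxyl and one ortho hydroxyl are benzylated while the last ortho hydroxyl stays locked in its hydrogen bond to the acetyl carbonyl and remains free.

Step 3
Reactants: 3 8-chloro-2,2-dimethylchromane-6-carbaldehyde; 5 1-[2,4-bis(benzyloxy)-6-hydroxyphenyl]ethan-1-one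
Product: 6 (E)-1-[2,4-bis(benzyloxy)-6-hydroxyphenyl]-3-(8-chloro-2,2-dimethylchroman-6-yl)prop-2-en-1-one
Conditions: KOH (50% aq.), EtOH/THF, rt
Reagents that add atoms: none
Why: Claisen–Schmidt aldol condensation of the methyl ketone enolate with the non-enolisable aldehyde, followed by E1cB dehydration, should give the thermodynamically favoured (E)-enone.

Step 4
Reactants: 6 (E)-1-[2,4-bis(benzyloxy)-6-hydroxyphenyl]-3-(8-chloro-2,2-dimethylchroman-6-yl)prop-2-en-1-one
Product: 7 5,7-bis(benzyloxy)-2-(8-chloro-2,2-dimethylchroman-6-yl)-4H-chromen-4-one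
Conditions: I2 (10 mol%), DMSO, 130 °C
Reagents that add atoms: none
Why: Iodine/DMSO oxidative cyclisation of a 2'-hydroxychalcone, in which 6-endo oxa-Michael addition of the free phenol gives the flavanone, α-iodination and loss of HI give the chromone, and DMSO reoxidises HI to I2.

Step 5
Reactants: 8 apigenin (5,7-dihydroxy-2-(4-hydroxyphenyl)-4H-chromen-4-one)
Product: 9 5,7-bis(benzyloxy)-2-[4-(benzyloxy)phenyl]-4H-chromen-4-one
Conditions: BnBr (4 equiv), K2CO3, Bu4NI (cat.), DMF, 80 °C
Reagents that add atoms: benzyl bromide, BrCc1ccccc1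
Why: Williamson etherification, with excess benzyl bromide, iodide catalysis and heat used to alkylate also the hydrogen-bonded 5-hydroxyl.

Step 6
Reactants: 9 5,7-bis(benzyloxy)-2-[4-(benzyloxy)phenyl]-4H-chromen-4-one
Product: 10 5,7-bis(benzyloxy)-2-[4-(benzyloxy)phenyl]-8-iodo-4H-chromen-4-one
Conditions: NIS (1.05 equiv), CF3CO2H (cat.), MeCN/CH2Cl2, 0 °C to rt
Reagents that add atoms: N-iodosuccinimide, O=C1CCC(=O)N1I
Why: Electrophilic aromatic iodination, expected at C8 because in 5-O-alkylated 5,7-dioxygenated flavones this carbon (ortho to the 7-ether and the ring oxygen, para to the 5-ether) is the most nucleophilic and less crowded than C6 between two benzyloxy groups.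

Step 7
Reactants: 7 5,7-bis(benzyloxy)-2-(8-chloro-2,2-dimethylchroman-6-yl)-4H-chromen-4-one; 10 5,7-bis(benzyloxy)-2-[4-(benzyloxy)phenyl]-8-iodo-4H-chromen-4-one
Product: 12 5,7-bis(benzyloxy)-8-[6-(5,7-bis(benzyloxy)-4-oxo-4H-chromen-2-yl)-2,2-dimethylchroman-8-yl]-2-[4-(benzyloxy)phenyl]-4H-chromen-4-one, via pinacol boronate 11 (not isolated)
Conditions: Pd2(dba)3 (2 mol%), XPhos (8 mol%), B2pin2 (1.1 equiv), KOAc, 1,4-dioxane, 110 °C; then 10 (0.9 equiv), aq. K3PO4, 100 °C
Reagents that add atoms: bis(pinacolato)diboron, CC1(C)OB(OC1(C)C)B1OC(C)(C)C(C)(C)O1 (its boryl group stands in 11 only and is lost again on the way to 12)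
Why: Miyaura borylation of the aryl chloride followed in the same flask by Suzuki–Miyaura coupling with iodide 10, the bulky dialkylbiarylphosphine supporting both oxidative addition into the electron-rich C–Cl bond and the tri-ortho-substituted biaryl coupling, with no stereocenter formed and the axis left uncontrolled.

Step 8
Reactants: 12 5,7-bis(benzyloxy)-8-[6-(5,7-bis(benzyloxy)-4-oxo-4H-chromen-2-yl)-2,2-dimethylchroman-8-yl]-2-[4-(benzyloxy)phenyl]-4H-chromen-4-one
Product: 13 8-[6-(5,7-dihydroxy-4-oxo-4H-chromen-2-yl)-2,2-dimethylchroman-8-yl]-5,7-dihydroxy-2-(4-hydroxyphenyl)-4H-chromen-4-one (CNP0127025.0)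
Conditions: H2 (1 atm), 10% Pd/C, THF/MeOH, rt
Reagents that add atoms: none
Why: Catalytic hydrogenolysis should cleave the five benzyl aryl ethers, while the chromone C2=C3 bonds and the non-benzylic tertiary alkyl aryl ether of the chromane are expected to survive at ambient pressure and temperature.

Compound list
1 | 3-chloro-4-iodobenzaldehyde | O=Cc1ccc(I)c(Cl)c1 | starting material
2 | 4-bromo-2-methylbutan-2-ol | CC(C)(O)CCBr | starting material
3 | 8-chloro-2,2-dimethylchromane-6-carbaldehyde | CC1(C)CCc2cc(C=O)cc(Cl)c2O1 | intermediate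
4 | 1-(2,4,6-trihydroxyphenyl)ethan-1-one (phloroacetophenone) | CC(=O)c1c(O)cc(O)cc1O | starting material
5 | 1-[2,4-bis(benzyloxy)-6-hydroxyphenyl]ethan-1-one | CC(=O)c1c(O)cc(OCc2ccccc2)cc1OCc1ccccc1 | intermediate
6 | (E)-1-[2,4-bis(benzyloxy)-6-hydroxyphenyl]-3-(8-chloro-2,2-dimethylchroman-6-yl)prop-2-en-1-one | CC1(C)CCc2cc(/C=C/C(=O)c3c(O)cc(OCc4ccccc4)cc3OCc3ccccc3)cc(Cl)c2O1 | intermediate
7 | 5,7-bis(benzyloxy)-2-(8-chloro-2,2-dimethylchroman-6-yl)-4H-chromen-4-one | CC1(C)CCc2cc(-c3cc(=O)c4c(OCc5ccccc5)cc(OCc5ccccc5)cc4o3)cc(Cl)c2O1 | intermediate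
8 | apigenin (5,7-dihydroxy-2-(4-hydroxyphenyl)-4H-chromen-4-one) | O=c1cc(-c2ccc(O)cc2)oc2cc(O)cc(O)c12 | starting material
9 | 5,7-bis(benzyloxy)-2-[4-(benzyloxy)phenyl]-4H-chromen-4-one | O=c1cc(-c2ccc(OCc3ccccc3)cc2)oc2cc(OCc3ccccc3)cc(OCc3ccccc3)c12 | intermediate
10 | 5,7-bis(benzyloxy)-2-[4-(benzyloxy)phenyl]-8-iodo-4H-chromen-4-one | O=c1cc(-c2ccc(OCc3ccccc3)cc2)oc2c(I)c(OCc3ccccc3)cc(OCc3ccccc3)c12 | intermediate
11 | 5,7-bis(benzyloxy)-2-[2,2-dimethyl-8-(4,4,5,5-tetramethyl-1,3,2-dioxaborolan-2-yl)chroman-6-yl]-4H-chromen-4-one (pinacol boronate, formed in the flask) | CC1(C)CCc2cc(-c3cc(=O)c4c(OCc5ccccc5)cc(OCc5ccccc5)cc4o3)cc(B3OC(C)(C)C(C)(C)O3)c2O1 | intermediate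
12 | 5,7-bis(benzyloxy)-8-[6-(5,7-bis(benzyloxy)-4-oxo-4H-chromen-2-yl)-2,2-dimethylchroman-8-yl]-2-[4-(benzyloxy)phenyl]-4H-chromen-4-one | CC1(C)CCc2cc(-c3cc(=O)c4c(OCc5ccccc5)cc(OCc5ccccc5)cc4o3)cc(-c3c(OCc4ccccc4)cc(OCc4ccccc4)c4c(=O)cc(-c5ccc(OCc6ccccc6)cc5)oc34)c2O1 | intermediate
13 | 8-[6-(5,7-dihydroxy-4-oxo-4H-chromen-2-yl)-2,2-dimethylchroman-8-yl]-5,7-dihydroxy-2-(4-hydroxyphenyl)-4H-chromen-4-one (CNP0127025.0) | CC1(C)CCc2cc(-c3cc(=O)c4c(O)cc(O)cc4o3)cc(-c3c(O)cc(O)c4c(=O)cc(-c5ccc(O)cc5)oc34)c2O1 | target

Total step count: 8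
Longest linear sequence: 5 steps (steps 1, 3, 4, 7, 8; the branch through steps 2, 3, 4, 7, 8 is equally long)

Steps most likely to fail

Step 1. After the ortho-alkylation, C–O reductive elimination from the crowded aryl-palladium alkoxide may be slower than protodepalladation or ortho-arylation by a second molecule of the iodide, and the formyl group may degrade under hot carbonate. The fallback uses known chemistry, sets out from 2 and comes back at 3. Nickel-catalysed reductive cross-electrophile coupling of 2 with purchased 3-bromo-5-chloro-4-fluorobenzaldehyde (O=Cc1cc(Cl)c(F)c(Br)c1) at its C–Br bond (NiBr2(dme), 4,4'-di-tert-butyl-2,2'-bipyridine, Zn, DMA, 60 °C) should give 3-chloro-4-fluoro-5-(3-hydroxy-3-methylbutyl)benzaldehyde F1. Treatment of F1 with NaH in THF/DMF at 0 °C to rt should then bring about an intramolecular SNAr reaction, the tertiary alkoxide displacing the fluoride para to the formyl group. The same aryl C–O bond is formed in the ring closure and the product is 3.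

Step 6. The iodination may fail to discriminate between C8 and C6 of ring A, or may run on to a second iodination at C6, C3 or ring B. The fallback sets out from 5 and comes back at 10; it fixes the iodine position before the chromone exists. Iodination of 5 next to the chelated hydroxyl (I2, HIO3, EtOH/H2O, 40 °C) should give 1-[4,6-bis(benzyloxy)-2-hydroxy-3-iodophenyl]ethan-1-one F2. Claisen–Schmidt condensation of F2 with purchased 4-(benzyloxy)benzaldehyde (O=Cc1ccc(OCc2ccccc2)cc1; KOH, EtOH/THF, rt) should give (E)-1-[4,6-bis(benzyloxy)-2-hydroxy-3-iodophenyl]-3-[4-(benzyloxy)phenyl]prop-2-en-1-one F3. Cyclisation of F3 with I2 (cat.) in DMSO at 130 °C places the iodine-bearing carbon at C8 and gives 10.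

Step 7. Borylation of the ortho-alkoxy aryl chloride may be sluggish, left-over diboron may borylate and homocouple the iodide, and protodeboronation may outrun the slow tri-ortho transmetalation. The fallback sets out from 7 and comes back at 12; it moves the hindered coupling to a small partner and builds the second chromone afterwards. The borylation of 7 is run alone and pinacol boronate 11 is isolated. Suzuki–Miyaura coupling of 11 with the iodoketone F2 (made from 5 as described for step 6; Pd(OAc)2, SPhos, K3PO4, toluene/H2O, 90 °C) should give 1-{4,6-bis(benzyloxy)-3-[6-(5,7-bis(benzyloxy)-4-oxo-4H-chromen-2-yl)-2,2-dimethylchroman-8-yl]-2-hydroxyphenyl}ethan-1-one F4. Claisen–Schmidt condensation of F4 with 4-(benzyloxy)benzaldehyde (KOH, EtOH/THF, rt) should give (E)-1-{4,6-bis(benzyloxy)-3-[6-(5,7-bis(benzyloxy)-4-oxo-4H-chromen-2-yl)-2,2-dimethylchroman-8-yl]-2-hydroxyphenyl}-3-[4-(benzyloxy)phenyl]prop-2-en-1-one F5. Oxidative cyclisation of F5 with I2 (cat.) in DMSO at 130 °C closes the pyranone ring of the apigenin unit and gives 12.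

Further compounds
F1 | step 1 | 3-chloro-4-fluoro-5-(3-hydroxy-3-methylbutyl)benzaldehyde | CC(C)(O)CCc1cc(C=O)cc(Cl)c1F
F2 | step 6 | 1-[4,6-bis(benzyloxy)-2-hydroxy-3-iodophenyl]ethan-1-one | CC(=O)c1c(O)c(I)c(OCc2ccccc2)cc1OCc1ccccc1
F3 | step 6 | (E)-1-[4,6-bis(benzyloxy)-2-hydroxy-3-iodophenyl]-3-[4-(benzyloxy)phenyl]prop-2-en-1-one | O=C(/C=C/c1ccc(OCc2ccccc2)cc1)c1c(O)c(I)c(OCc2ccccc2)cc1OCc1ccccc1
F4 | step 7 | 1-{4,6-bis(benzyloxy)-3-[6-(5,7-bis(benzyloxy)-4-oxo-4H-chromen-2-yl)-2,2-dimethylchroman-8-yl]-2-hydroxyphenyl}ethan-1-one | CC(=O)c1c(O)c(-c2cc(-c3cc(=O)c4c(OCc5ccccc5)cc(OCc5ccccc5)cc4o3)cc3c2OC(C)(C)CC3)c(OCc2ccccc2)cc1OCc1ccccc1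
F5 | step 7 | (E)-1-{4,6-bis(benzyloxy)-3-[6-(5,7-bis(benzyloxy)-4-oxo-4H-chromen-2-yl)-2,2-dimethylchroman-8-yl]-2-hydroxyphenyl}-3-[4-(benzyloxy)phenyl]prop-2-en-1-one | O=C(/C=C/c1ccc(OCc2ccccc2)cc1)c1c(O)c(-c2cc(-c3cc(=O)c4c(OCc5ccccc5)cc(OCc5ccccc5)cc4o3)cc3c2OC(C)(C)CC3)c(OCc2ccccc2)cc1OCc1ccccc1
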